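## Retrosynthetic overview

1. The target comes from acid deprotection of its N-Boc / O-TBS / dimethyl-acetal form, which comes from alkene-selective hydrogenation of a bis-(Z)-olefin.
2. The bis-olefin comes from a double Wittig reaction: a C19 bis-ylide carrying the masked E-enal plus two equivalents of a piperidin-6-yl-acetaldehyde.
3. The C19 core comes from self-aldol condensation of 10-bromodecanal (from decane-1,10-diol), which fixes the E-2-alkylalk-2-enal.
4. The piperidine aldehyde comes from intramolecular aza-Michael addition of NHBoc onto an E-enal (6-exo, sets C6); the enal comes from cross-metathesis with crotonaldehyde.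
5. The syn amino alcohol (C2, C3) comes from L-alanine methyl ester by chelation-controlled reductive butenylation. The piperidine is the only ring formed: it is closed once, before coupling, and used twice.

Assumption: piperidine numbering is N1, C2 (CH3), C3 (O), C6 (side chain); both rings of the target are (2S,3S,6R), all-cis, and the enal is E. Commercial but-3-enylmagnesium bromide solution is taken as a starting material.

## Route

Step 1
Reactants: 1 L-alanine methyl ester hydrochloride
Product: 2 methyl (2S)-2-[(diphenylmethylidene)amino]propanoate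
Conditions: Ph2C=NH (1.0 equiv), CH2Cl2, rt, 24 h
Reagents that add atoms: benzophenone imine, N=C(c1ccccc1)c1ccccc1
Why: O'Donnell transimination, driven by precipitation of NH4Cl, runs without base, so the alanine stereocentre (the future C2) is untouched.

Step 2
Reactants: 2 methyl (2S)-2-[(diphenylmethylidene)amino]propanoate; 3 but-3-en-1-ylmagnesium bromide
Product: 5 (2S,3S)-2-[(diphenylmethylidene)amino]hept-6-en-3-ol, via aluminoxy acetal 4 (not isolated)
Conditions: i-Bu2AlH·i-Bu3Al (1:1, 1.1 equiv), CH2Cl2, −78 °C; then 3 (3 equiv, THF), −78 °C → rt; aq. NaHCO3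
Reagents that add atoms: none
Why: Polt one-pot reductive alkylation: the ester stops at the aluminoxy acetal (no free, racemisable aldehyde), and the Grignard reagent adds to the N,O-chelated aldehyde (Cram chelate) from the face opposite the C2 methyl, giving the threo (syn, 2S,3S) amino alcohol with expected dr of about 8:1 or better.

Step 3
Reactants: 5 (2S,3S)-2-[(diphenylmethylidene)amino]hept-6-en-3-ol
Product: 7 tert-butyl N-[(2S,3S)-3-hydroxyhept-6-en-2-yl]carbamate, via amino alcohol hydrochloride 6 (not isolated)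
Conditions: 1 M aq. HCl/THF (1:1), rt, 2 h; then NaHCO3 (pH 8), Boc2O (1.2 equiv), rt
Reagents that add atoms: di-tert-butyl dicarbonate, CC(C)(C)OC(=O)OC(=O)OC(C)(C)C
Why: Ketimine hydrolysis followed by carbamate formation touches neither stereocentre, and the minor anti diastereomer is removed by chromatography at this stage.

Step 4
Reactants: 7 tert-butyl N-[(2S,3S)-3-hydroxyhept-6-en-2-yl]carbamate
Product: 8 tert-butyl N-[(2S,3S)-3-(tert-butyldimethylsilyloxy)hept-6-en-2-yl]carbamate
Conditions: TBSCl (1.5 equiv), imidazole (3 equiv), DMF, rt → 40 °C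
Reagents that add atoms: tert-butyldimethylsilyl chloride, CC(C)(C)[Si](C)(C)Cl
Why: Corey silylation of the secondary alcohol blocks the competing 5-exo oxa-Michael addition later and leaves the carbamate N–H free.

Step 5
Reactants: 8 tert-butyl N-[(2S,3S)-3-(tert-butyldimethylsilyloxy)hept-6-en-2-yl]carbamate; 9 (E)-crotonaldehyde
Product: 10 tert-butyl N-[(2S,3S,6E)-3-(tert-butyldimethylsilyloxy)-8-oxooct-6-en-2-yl]carbamate
Conditions: Hoveyda–Grubbs II (5 mol%), 9 (5 equiv), CH2Cl2, 40 °C
Reagents that add atoms: none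
Why: Olefin cross-metathesis of a terminal alkene with an excess of an electron-poor partner is E-selective, loses propene, and tolerates NHBoc and OTBS.

Step 6
Reactants: 10 tert-butyl N-[(2S,3S,6E)-3-(tert-butyldimethylsilyloxy)-8-oxooct-6-en-2-yl]carbamate
Product: 11 tert-butyl (2S,3S,6S)-3-(tert-butyldimethylsilyloxy)-2-methyl-6-(2-oxoethyl)piperidine-1-carboxylate
Conditions: (R)-α,α-bis[3,5-bis(trifluoromethyl)phenyl]prolinol TMS ether (20 mol%), PhCO2H (20 mol%), CHCl3, −30 → −10 °C
Reagents that add atoms: none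
Why: 6-exo-trig intramolecular aza-Michael addition under iminium catalysis (Jørgensen–Hayashi catalyst): in the E-iminium ion the CAr2OTMS group of the (R)-catalyst covers the Re face of C6, so the carbamate nitrogen adds to the Si face and the new C6 centre is cis to the C2 methyl (6S by CIP here, the 6R centre of the target).

Step 7
Reactants: 12 decane-1,10-diol
Product: 13 10-bromodecan-1-ol
Conditions: 48% aq. HBr (1.1 equiv), toluene, reflux (Dean–Stark)
Reagents that add atoms: hydrogen bromide, Br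
Why: SN2 monobromination in the two-phase HBr/toluene system, where the bromo alcohol is extracted into toluene and shielded from a second substitution.

Step 8
Reactants: 13 10-bromodecan-1-ol
Product: 14 10-bromodecanal
Conditions: TEMPO (10 mol%), PhI(OAc)2 (1.1 equiv), CH2Cl2, rt
Reagents that add atoms: none
Why: TEMPO/BAIB oxidation stops cleanly at the aldehyde and does not touch the primary bromide.

Step 9
Reactants: 14 10-bromodecanal (2 equiv)
Product: 16 (2E)-12-bromo-2-(8-bromooctyl)dodec-2-enal, via aldol adduct 15 (not isolated)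
Conditions: Bn2NH·CF3CO2H (20 mol%), toluene, 70 °C
Reagents that add atoms: none
Why: Ammonium-salt-catalysed self-aldol condensation (enamine plus iminium) followed by dehydration gives the thermodynamic E-2-alkylalk-2-enal (β-alkyl trans to CHO), the geometry of the target, while the weakly nucleophilic amine salt spares the bromides.

Step 10
Reactants: 16 (2E)-12-bromo-2-(8-bromooctyl)dodec-2-enal
Product: 17 (9E)-1,19-dibromo-9-(dimethoxymethyl)nonadec-9-ene
Conditions: HC(OMe)3 (6 equiv, neat), PPTS (5 mol%), rt; Et3N quench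
Reagents that add atoms: trimethyl orthoformate, COC(OC)OC
Why: Mild acetalisation masks the aldehyde against the ylide chemistry and makes the trisubstituted alkene a hindered, non-conjugated olefin without changing its geometry.

Step 11
Reactants: 17 (9E)-1,19-dibromo-9-(dimethoxymethyl)nonadec-9-ene
Product: 18 [(9E)-9-(dimethoxymethyl)nonadec-9-ene-1,19-diyl]bis(triphenylphosphonium) dibromide
Conditions: PPh3 (2.4 equiv), K2CO3 (trace), MeCN, reflux, 48 h
Reagents that add atoms: triphenylphosphine, c1ccc(cc1)P(c1ccccc1)c1ccccc1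
Why: Double SN2 quaternisation of two unhindered primary bromides under neutral, buffered conditions that the acetal survives.

Step 12
Reactants: 18 [(9E)-9-(dimethoxymethyl)nonadec-9-ene-1,19-diyl]bis(triphenylphosphonium) dibromide; 11 tert-butyl (2S,3S,6S)-3-(tert-butyldimethylsilyloxy)-2-methyl-6-(2-oxoethyl)piperidine-1-carboxylate (2.2 equiv)
Product: 20 di-tert-butyl (2S,2'S,3S,3'S,6S,6'S)-6,6'-[(2Z,11E,21Z)-11-(dimethoxymethyl)tricosa-2,11,21-triene-1,23-diyl]bis[3-(tert-butyldimethylsilyloxy)-2-methylpiperidine-1-carboxylate], via bis-ylide 19 (not isolated)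
Conditions: KHMDS (2.05 equiv), THF, −78 → 0 °C; then 11, −78 °C → rt
Reagents that add atoms: none
Why: Double Wittig olefination with a non-stabilised bis-ylide joins both head groups in one operation (Z-olefins, geometry irrelevant), and adding the aldehyde at −78 °C lets olefination outrun enolisation or retro-Michael opening, so C6 is not scrambled.

Step 13
Reactants: 20 the bis-(Z)-olefin from step 12
Product: 21 di-tert-butyl (2S,2'S,3S,3'S,6R,6'R)-6,6'-[(11E)-11-(dimethoxymethyl)tricos-11-ene-1,23-diyl]bis[3-(tert-butyldimethylsilyloxy)-2-methylpiperidine-1-carboxylate]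
Conditions: H2 (1 atm), RhCl(PPh3)3 (10 mol%), benzene/EtOH (1:1), rt
Reagents that add atoms: none
Why: Homogeneous hydrogenation with Wilkinson's catalyst reduces the two cis-1,2-disubstituted alkenes far faster than the hindered trisubstituted allylic-acetal alkene, which keeps its E geometry (the C6 descriptor changes from S to R only through CIP priorities).

Step 14
Reactants: 21 the protected dimer from step 13
Product: 22 (2E)-2-{10-[(2R,5S,6S)-5-hydroxy-6-methylpiperidin-2-yl]decyl}-14-[(2R,5S,6S)-5-hydroxy-6-methylpiperidin-2-yl]tetradec-2-enal (CNP0177491.1)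
Conditions: 4 M HCl in 1,4-dioxane/H2O (5:1), 0 °C → rt; then aq. K2CO3 (pH 10), extraction
Reagents that add atoms: water, O
Why: A single acidolysis removes both Boc groups, cleaves both TBS ethers and hydrolyses the dimethyl acetal to the conjugated E-enal, with the amines protonated throughout and no stereocentre affected.

## Compound list

1 | L-alanine methyl ester hydrochloride | C[C@H](N)C(=O)OC.Cl | starting material
2 | methyl (2S)-2-[(diphenylmethylidene)amino]propanoate | C[C@H](N=C(c1ccccc1)c1ccccc1)C(=O)OC | intermediate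
3 | but-3-en-1-ylmagnesium bromide | C=CCC[Mg]Br | starting material
4 | aluminoxy acetal: diisobutylaluminium O-derivative of the methyl hemiacetal of (2S)-2-[(diphenylmethylidene)amino]propanal (acetal carbon unassigned) | C[C@H](N=C(c1ccccc1)c1ccccc1)C(OC)O[Al](CC(C)C)CC(C)C | intermediate (not isolated)
5 | (2S,3S)-2-[(diphenylmethylidene)amino]hept-6-en-3-ol (in equilibrium with its 2,2-diphenyloxazolidine tautomer) | C[C@H](N=C(c1ccccc1)c1ccccc1)[C@@H](O)CCC=C | intermediate
6 | (2S,3S)-2-aminohept-6-en-3-ol hydrochloride | C[C@H](N)[C@@H](O)CCC=C.Cl | intermediate (not isolated)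
7 | tert-butyl N-[(2S,3S)-3-hydroxyhept-6-en-2-yl]carbamate | C[C@H](NC(=O)OC(C)(C)C)[C@@H](O)CCC=C | intermediate
8 | tert-butyl N-[(2S,3S)-3-(tert-butyldimethylsilyloxy)hept-6-en-2-yl]carbamate | C[C@H](NC(=O)OC(C)(C)C)[C@@H](O[Si](C)(C)C(C)(C)C)CCC=C | intermediate
9 | (E)-crotonaldehyde | C/C=C/C=O | starting material
10 | tert-butyl N-[(2S,3S,6E)-3-(tert-butyldimethylsilyloxy)-8-oxooct-6-en-2-yl]carbamate | C[C@H](NC(=O)OC(C)(C)C)[C@@H](O[Si](C)(C)C(C)(C)C)CC/C=C/C=O | intermediate
11 | tert-butyl (2S,3S,6S)-3-(tert-butyldimethylsilyloxy)-2-methyl-6-(2-oxoethyl)piperidine-1-carboxylate (all-cis) | C[C@@H]1N(C(=O)OC(C)(C)C)[C@H](CC=O)CC[C@@H]1O[Si](C)(C)C(C)(C)C | intermediate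
12 | decane-1,10-diol | OCCCCCCCCCCO | starting material
13 | 10-bromodecan-1-ol | OCCCCCCCCCCBr | intermediate
14 | 10-bromodecanal | O=CCCCCCCCCCBr | intermediate
15 | aldol adduct: 12-bromo-2-(8-bromooctyl)-3-hydroxydodecanal (diastereomer mixture) | BrCCCCCCCCCC(O)C(C=O)CCCCCCCCBr | intermediate (not isolated)
16 | (2E)-12-bromo-2-(8-bromooctyl)dodec-2-enal | BrCCCCCCCCC/C=C(/C=O)CCCCCCCCBr | intermediate
17 | (9E)-1,19-dibromo-9-(dimethoxymethyl)nonadec-9-ene | BrCCCCCCCCC/C=C(/C(OC)OC)CCCCCCCCBr | intermediate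
18 | [(9E)-9-(dimethoxymethyl)nonadec-9-ene-1,19-diyl]bis(triphenylphosphonium) dibromide | c1ccccc1[P+](c1ccccc1)(c1ccccc1)CCCCCCCCC/C=C(/C(OC)OC)CCCCCCCC[P+](c1ccccc1)(c1ccccc1)c1ccccc1.[Br-].[Br-] | intermediate
19 | bis-ylide: (9E)-9-(dimethoxymethyl)nonadec-9-ene-1,19-diylidenebis(triphenylphosphorane) | c1ccccc1P(c1ccccc1)(c1ccccc1)=CCCCCCCCC/C=C(/C(OC)OC)CCCCCCCC=P(c1ccccc1)(c1ccccc1)c1ccccc1 | intermediate (not isolated)
20 | di-tert-butyl (2S,2'S,3S,3'S,6S,6'S)-6,6'-[(2Z,11E,21Z)-11-(dimethoxymethyl)tricosa-2,11,21-triene-1,23-diyl]bis[3-(tert-butyldimethylsilyloxy)-2-methylpiperidine-1-carboxylate] | C[C@@H]1N(C(=O)OC(C)(C)C)[C@H](C/C=C\CCCCCCCC/C=C(/C(OC)OC)CCCCCCC/C=C\C[C@@H]2CC[C@H](O[Si](C)(C)C(C)(C)C)[C@H](C)N2C(=O)OC(C)(C)C)CC[C@@H]1O[Si](C)(C)C(C)(C)C | intermediate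
21 | di-tert-butyl (2S,2'S,3S,3'S,6R,6'R)-6,6'-[(11E)-11-(dimethoxymethyl)tricos-11-ene-1,23-diyl]bis[3-(tert-butyldimethylsilyloxy)-2-methylpiperidine-1-carboxylate] | C[C@@H]1N(C(=O)OC(C)(C)C)[C@H](CCCCCCCCCCC/C=C(/C(OC)OC)CCCCCCCCCC[C@@H]2CC[C@H](O[Si](C)(C)C(C)(C)C)[C@H](C)N2C(=O)OC(C)(C)C)CC[C@@H]1O[Si](C)(C)C(C)(C)C | intermediate
22 | (2E)-2-{10-[(2R,5S,6S)-5-hydroxy-6-methylpiperidin-2-yl]decyl}-14-[(2R,5S,6S)-5-hydroxy-6-methylpiperidin-2-yl]tetradec-2-enal | C[C@@H]1N[C@H](CCCCCCCCCCC/C=C(/C=O)CCCCCCCCCC[C@@H]2CC[C@H](O)[C@H](C)N2)CC[C@@H]1O | target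

## Step count and risks

Total step count: 14.
Longest linear sequence: 9 steps (1–6, then 12–14). The core branch is steps 7–11 (5 steps), so the ratio is 9/14.

The three steps most likely to fail:

**Step 6 (organocatalytic aza-Michael).** The carbamate nitrogen sits on a hindered secondary carbon and the catalyst may be mismatched with the substrate, so conversion or the cis:trans ratio at C6 may be poor. The fallback sets out from 8 and comes back at 11. Cross-metathesis of 8 with methyl acrylate (Hoveyda–Grubbs II) gives methyl (2E,6S,7S)-7-[(tert-butoxycarbonyl)amino]-6-(tert-butyldimethylsilyloxy)oct-2-enoate F1. TMSOTf/2,6-lutidine, then MeOH, removes the Boc group without touching the TBS ether. The free primary amine then cyclises under substrate control (K2CO3, MeOH) through a chair with the C2 methyl and the acetate arm equatorial, giving methyl 2-[(2S,5S,6S)-5-(tert-butyldimethylsilyloxy)-6-methylpiperidin-2-yl]acetate F2. This 2,6-cis NH-piperidine is also the more stable isomer, so any trans material can be equilibrated by retro-Michael/Michael. Boc2O gives tert-butyl (2S,3S,6S)-3-(tert-butyldimethylsilyloxy)-6-(2-methoxy-2-oxoethyl)-2-methylpiperidine-1-carboxylate F3, and DIBAL-H (toluene, −78 °C) reduces the ester to aldehyde 11.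

**Step 12 (double Wittig).** The β-carbamoyl aldehyde can enolise or open by retro-Michael under the basic ylide, and a double coupling on a bis-phosphonium salt may stall at the mono-olefin. The fallback sets out from 11 and 17 and comes back at 21, replacing olefination by an sp3–sp3 coupling (it also bypasses step 13). NaBH4 reduces 11 to tert-butyl (2S,3S,6S)-3-(tert-butyldimethylsilyloxy)-6-(2-hydroxyethyl)-2-methylpiperidine-1-carboxylate F4. I2/PPh3/imidazole converts it into tert-butyl (2S,3S,6S)-3-(tert-butyldimethylsilyloxy)-6-(2-iodoethyl)-2-methylpiperidine-1-carboxylate F5. Dibromide 17 is turned with Mg (THF) into the bis-Grignard reagent [(9E)-9-(dimethoxymethyl)nonadec-9-ene-1,19-diyl]bis(magnesium bromide) F6. F6 is coupled with two equivalents of F5 under Li2CuCl4 catalysis (THF/NMP, −20 °C, kept cold to avoid SN2' attack on the allylic acetal) to give 21 directly.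

**Step 13 (selective hydrogenation).** Over-reduction or isomerisation of the central trisubstituted alkene would destroy the enal. The fallback sets out from 14 and 11 and comes back at 22; it forms the enal only after all hydrogenation is done. Acetalisation of 14 with HC(OMe)3/PPTS gives 10-bromo-1,1-dimethoxydecane F7, and PPh3 (MeCN, reflux) gives (10,10-dimethoxydecyl)triphenylphosphonium bromide F8. Its ylide (KHMDS) reacts with 11 to give tert-butyl (2S,3S,6S)-3-(tert-butyldimethylsilyloxy)-6-[(2Z)-12,12-dimethoxydodec-2-en-1-yl]-2-methylpiperidine-1-carboxylate F9. Unselective hydrogenation (H2, Pd/C, EtOAc) gives tert-butyl (2S,3S,6R)-3-(tert-butyldimethylsilyloxy)-6-(12,12-dimethoxydodecyl)-2-methylpiperidine-1-carboxylate F10. Mild hydrolysis (PPTS, acetone/H2O) gives tert-butyl (2S,3S,6R)-3-(tert-butyldimethylsilyloxy)-2-methyl-6-(12-oxododecyl)piperidine-1-carboxylate F11. Self-aldol condensation of F11 (Bn2NH·CF3CO2H, toluene, 70 °C) gives di-tert-butyl (2S,2'S,3S,3'S,6R,6'R)-6,6'-[(11E)-11-formyltricos-11-ene-1,23-diyl]bis[3-(tert-butyldimethylsilyloxy)-2-methylpiperidine-1-carboxylate] F12. The conditions of step 14 then convert F12 into 22.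

## Further compounds

F1 | step 6 | methyl (2E,6S,7S)-7-[(tert-butoxycarbonyl)amino]-6-(tert-butyldimethylsilyloxy)oct-2-enoate | C[C@H](NC(=O)OC(C)(C)C)[C@@H](O[Si](C)(C)C(C)(C)C)CC/C=C/C(=O)OC
F2 | step 6 | methyl 2-[(2S,5S,6S)-5-(tert-butyldimethylsilyloxy)-6-methylpiperidin-2-yl]acetate | C[C@@H]1N[C@H](CC(=O)OC)CC[C@@H]1O[Si](C)(C)C(C)(C)C
F3 | step 6 | tert-butyl (2S,3S,6S)-3-(tert-butyldimethylsilyloxy)-6-(2-methoxy-2-oxoethyl)-2-methylpiperidine-1-carboxylate | C[C@@H]1N(C(=O)OC(C)(C)C)[C@H](CC(=O)OC)CC[C@@H]1O[Si](C)(C)C(C)(C)C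
F4 | step 12 | tert-butyl (2S,3S,6S)-3-(tert-butyldimethylsilyloxy)-6-(2-hydroxyethyl)-2-methylpiperidine-1-carboxylate | C[C@@H]1N(C(=O)OC(C)(C)C)[C@H](CCO)CC[C@@H]1O[Si](C)(C)C(C)(C)C
F5 | step 12 | tert-butyl (2S,3S,6S)-3-(tert-butyldimethylsilyloxy)-6-(2-iodoethyl)-2-methylpiperidine-1-carboxylate | C[C@@H]1N(C(=O)OC(C)(C)C)[C@H](CCI)CC[C@@H]1O[Si](C)(C)C(C)(C)C
F6 | step 12 | [(9E)-9-(dimethoxymethyl)nonadec-9-ene-1,19-diyl]bis(magnesium bromide) | Br[Mg]CCCCCCCCC/C=C(/C(OC)OC)CCCCCCCC[Mg]Br
F7 | step 13 | 10-bromo-1,1-dimethoxydecane | COC(OC)CCCCCCCCCBr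
F8 | step 13 | (10,10-dimethoxydecyl)triphenylphosphonium bromide | COC(OC)CCCCCCCCC[P+](c1ccccc1)(c1ccccc1)c1ccccc1.[Br-]
F9 | step 13 | tert-butyl (2S,3S,6S)-3-(tert-butyldimethylsilyloxy)-6-[(2Z)-12,12-dimethoxydodec-2-en-1-yl]-2-methylpiperidine-1-carboxylate | C[C@@H]1N(C(=O)OC(C)(C)C)[C@H](C/C=C\CCCCCCCCC(OC)OC)CC[C@@H]1O[Si](C)(C)C(C)(C)C
F10 | step 13 | tert-butyl (2S,3S,6R)-3-(tert-butyldimethylsilyloxy)-6-(12,12-dimethoxydodecyl)-2-methylpiperidine-1-carboxylate | C[C@@H]1N(C(=O)OC(C)(C)C)[C@H](CCCCCCCCCCCC(OC)OC)CC[C@@H]1O[Si](C)(C)C(C)(C)C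
F11 | step 13 | tert-butyl (2S,3S,6R)-3-(tert-butyldimethylsilyloxy)-2-methyl-6-(12-oxododecyl)piperidine-1-carboxylate | C[C@@H]1N(C(=O)OC(C)(C)C)[C@H](CCCCCCCCCCCC=O)CC[C@@H]1O[Si](C)(C)C(C)(C)C
F12 | step 13 | di-tert-butyl (2S,2'S,3S,3'S,6R,6'R)-6,6'-[(11E)-11-formyltricos-11-ene-1,23-diyl]bis[3-(tert-butyldimethylsilyloxy)-2-methylpiperidine-1-carboxylate] | C[C@@H]1N(C(=O)OC(C)(C)C)[C@H](CCCCCCCCCCC/C=C(/C=O)CCCCCCCCCC[C@@H]2CC[C@H](O[Si](C)(C)C(C)(C)C)[C@H](C)N2C(=O)OC(C)(C)C)CC[C@@H]1O[Si](C)(C)C(C)(C)C
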